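**Retrosynthetic overview**
- The target comes from hydrogenolysis of its penta-O-benzyl ether; the single methyl ether is carried from the start.
- Both pyranone rings (ring C of each flavone) are closed last and together, by I2/DMSO oxidative cyclisation of a biaryl bis(2'-hydroxychalcone). The one free phenol on each ring A fixes 8-linkage in one half and 6-linkage in the other.
- Key disconnection: the two C(alpha)–C(beta) bonds of the bichalcone, made by a twofold intermolecular Claisen–Schmidt aldol condensation of a biaryl bis(acetophenone) with 4-(benzyloxy)benzaldehyde, which brings in both rings B.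
- The biaryl bond between the two rings A is made before any heterocycle, by Suzuki–Miyaura coupling of two differently protected 3-iodophloroacetophenones (fragment 1 as pinacol boronate, fragment 2 as iodide).
- Each fragment comes from phloroacetophenone by chelation-controlled O-alkylation and iodination ortho to the chelated phenol. Ring order: rings A (bought), biaryl, rings B attached by aldol, rings C.

Assumption: the SMILES has no stereodescriptor and the molecule has no stereocentre, so the tetra-ortho-substituted biaryl axis is left uncontrolled and the compound is made as drawn (racemic about the axis).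

**Step 1**
Reactants: 1 1-(2,4,6-trihydroxyphenyl)ethanone (phloroacetophenone)
Product: 2 1-(2,6-dihydroxy-4-methoxyphenyl)ethanone
Conditions: Me2SO4 (1.0 equiv), K2CO3 (1.0 equiv), acetone, rt to 50 °C
Reagents that add atoms: dimethyl sulfate, COS(=O)(=O)OC
Why: Williamson O-methylation goes to the 4-OH, the only hydroxyl not hydrogen-bonded to the acetyl carbonyl and the most acidic one.

**Step 2**
Reactants: 2 1-(2,6-dihydroxy-4-methoxyphenyl)ethanone
Product: 3 1-[2-(benzyloxy)-6-hydroxy-4-methoxyphenyl]ethanone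
Conditions: BnBr (1.05 equiv), K2CO3, acetone, reflux
Reagents that add atoms: benzyl bromide, BrCc1ccccc1
Why: Williamson etherification of a symmetric diol gives one product, and the remaining phenol stays chelated to the ketone and resists a second alkylation.

**Step 3**
Reactants: 3 1-[2-(benzyloxy)-6-hydroxy-4-methoxyphenyl]ethanone
Product: 4 1-[6-(benzyloxy)-2-hydroxy-3-iodo-4-methoxyphenyl]ethanone
Conditions: NIS (1.0 equiv), TFA (cat.), MeCN, 0 °C to rt
Reagents that add atoms: N-iodosuccinimide, O=C1CCC(=O)N1I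
Why: Electrophilic aromatic iodination goes to C3, ortho to the free chelated phenol and less hindered than C5 (flanked by OMe and OBn), as is known for 2-hydroxy-4,6-dialkoxyacetophenones.

**Step 4**
Reactants: 4 1-[6-(benzyloxy)-2-hydroxy-3-iodo-4-methoxyphenyl]ethanone
Product: 5 1-[6-(benzyloxy)-3-iodo-4-methoxy-2-(methoxymethoxy)phenyl]ethanone
Conditions: NaH (1.1 equiv), MOMCl, DMF, 0 °C to rt
Reagents that add atoms: chloromethyl methyl ether, COCCl
Why: Williamson-type O-alkylation of the sodium phenoxide masks the phenol next to iodine for the palladium steps with a group that can later be removed beside benzyl and methyl ethers.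

**Step 5**
Reactants: 5 1-[6-(benzyloxy)-3-iodo-4-methoxy-2-(methoxymethoxy)phenyl]ethanone
Product: 6 1-[6-(benzyloxy)-4-methoxy-2-(methoxymethoxy)-3-(4,4,5,5-tetramethyl-1,3,2-dioxaborolan-2-yl)phenyl]ethanone
Conditions: B2pin2, Pd(OAc)2 (5 mol%), SPhos (10 mol%), KOAc, 1,4-dioxane, 90 °C
Reagents that add atoms: bis(pinacolato)diboron, CC1(C)OB(OC1(C)C)B1OC(C)(C)C(C)(C)O1
Why: Miyaura borylation, in which SPhos-ligated zerovalent palladium inserts into the hindered electron-rich C–I bond and the acetate-assisted transmetalation leaves the ketone untouched.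

**Step 6**
Reactants: 1 1-(2,4,6-trihydroxyphenyl)ethanone
Product: 7 1-[4-(benzyloxy)-2,6-dihydroxyphenyl]ethanone
Conditions: BnBr (1.0 equiv, slow addition), K2CO3 (1.0 equiv), DMF, 0 °C to rt
Reagents that add atoms: benzyl bromide, BrCc1ccccc1
Why: Williamson etherification selective for the non-chelated 4-OH, as in step 1; the dibenzyl ether by-product is removed by chromatography.

**Step 7**
Reactants: 7 1-[4-(benzyloxy)-2,6-dihydroxyphenyl]ethanone
Product: 8 1-[4-(benzyloxy)-2-hydroxy-6-(methoxymethoxy)phenyl]ethanone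
Conditions: MOMCl (1.1 equiv), K2CO3, acetone, 0 °C to rt
Reagents that add atoms: chloromethyl methyl ether, COCCl
Why: Mono-O-alkylation of a symmetric diol gives one product, and the second phenol stays chelated and unreactive, which marks the oxygen that will later close ring C.

**Step 8**
Reactants: 8 1-[4-(benzyloxy)-2-hydroxy-6-(methoxymethoxy)phenyl]ethanone
Product: 9 1-[4-(benzyloxy)-2-hydroxy-3-iodo-6-(methoxymethoxy)phenyl]ethanone
Conditions: NIS (1.0 equiv), DMF, 0 °C to rt
Reagents that add atoms: N-iodosuccinimide, O=C1CCC(=O)N1I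
Why: Electrophilic aromatic iodination again goes ortho to the free chelated phenol (C3, between OH and OBn), and acid-free NIS leaves the MOM acetal intact.

**Step 9**
Reactants: 9 1-[4-(benzyloxy)-2-hydroxy-3-iodo-6-(methoxymethoxy)phenyl]ethanone
Product: 10 1-[2,4-bis(benzyloxy)-3-iodo-6-(methoxymethoxy)phenyl]ethanone
Conditions: BnBr (1.5 equiv), K2CO3, DMF, 60 °C
Reagents that add atoms: benzyl bromide, BrCc1ccccc1
Why: Williamson etherification of the chelated phenol under forcing conditions puts the lasting benzyl group on the oxygen next to iodine (the future 5-O of the 6-linked unit).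

**Step 10**
Reactants: 6 1-[6-(benzyloxy)-4-methoxy-2-(methoxymethoxy)-3-(4,4,5,5-tetramethyl-1,3,2-dioxaborolan-2-yl)phenyl]ethanone (1.3 equiv); 10 1-[2,4-bis(benzyloxy)-3-iodo-6-(methoxymethoxy)phenyl]ethanone
Product: 11 1,1'-[2',4,6'-tris(benzyloxy)-6-methoxy-2,4'-bis(methoxymethoxy)biphenyl-3,3'-diyl]diethanone (racemic about the axis)
Conditions: Pd2(dba)3 (5 mol%), SPhos (20 mol%), K3PO4, toluene/H2O 10:1, 100 °C
Reagents that add atoms: none
Why: Suzuki–Miyaura cross-coupling, in which the bulky electron-rich biarylphosphine allows a tetra-ortho-alkoxy biaryl to form; the new axis is formed without control because the target carries no descriptor for it.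

**Step 11**
Reactants: 11 1,1'-[2',4,6'-tris(benzyloxy)-6-methoxy-2,4'-bis(methoxymethoxy)biphenyl-3,3'-diyl]diethanone
Product: 12 1,1'-[2',4,6'-tris(benzyloxy)-2,4'-dihydroxy-6-methoxybiphenyl-3,3'-diyl]diethanone
Conditions: 3 M HCl, MeOH/THF, 50 °C
Reagents that add atoms: none
Why: Acid-catalysed acetal cleavage (transacetalisation to methanol) removes both MOM groups and leaves benzyl and methyl ethers alone, so each ring A now has exactly one free phenol.

**Step 12 (key step)**
Reactants: 12 1,1'-[2',4,6'-tris(benzyloxy)-2,4'-dihydroxy-6-methoxybiphenyl-3,3'-diyl]diethanone; 13 4-(benzyloxy)benzaldehyde (3 equiv)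
Product: 15 (2E,2'E)-1,1'-[2',4,6'-tris(benzyloxy)-2,4'-dihydroxy-6-methoxybiphenyl-3,3'-diyl]bis{3-[4-(benzyloxy)phenyl]prop-2-en-1-one}, via bis-aldol adduct 14 (not isolated)
Conditions: KOH (50% aq., excess), EtOH/THF, rt, 48 h; dil. HCl work-up
Reagents that add atoms: none
Why: Twofold Claisen–Schmidt (crossed aldol) condensation, in which each methyl ketone enolate adds to the non-enolisable aldehyde and E1cB dehydration gives the thermodynamically favoured E-enones.

**Step 13**
Reactants: 15 (2E,2'E)-1,1'-[2',4,6'-tris(benzyloxy)-2,4'-dihydroxy-6-methoxybiphenyl-3,3'-diyl]bis{3-[4-(benzyloxy)phenyl]prop-2-en-1-one}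
Product: 17 5-(benzyloxy)-8-{5,7-bis(benzyloxy)-2-[4-(benzyloxy)phenyl]-4-oxo-4H-chromen-6-yl}-2-[4-(benzyloxy)phenyl]-7-methoxy-4H-chromen-4-one, via bis-flavanone 16 (not isolated)
Conditions: I2 (0.3 equiv), DMSO, 130 °C, 3 h; aq. Na2S2O3 work-up
Reagents that add atoms: none
Why: I2/DMSO oxidative cyclisation, in which the single free phenol of each ring A closes by oxa-Michael addition and alpha-iodination with loss of HI gives the flavone, DMSO re-oxidising HI to I2.

**Step 14**
Reactants: 17 5-(benzyloxy)-8-{5,7-bis(benzyloxy)-2-[4-(benzyloxy)phenyl]-4-oxo-4H-chromen-6-yl}-2-[4-(benzyloxy)phenyl]-7-methoxy-4H-chromen-4-one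
Product: 18 5-hydroxy-8-[5,7-dihydroxy-2-(4-hydroxyphenyl)-4-oxo-4H-chromen-6-yl]-2-(4-hydroxyphenyl)-7-methoxy-4H-chromen-4-one (7'-O-methylagathisflavone)
Conditions: H2 (1 atm), 10% Pd/C, THF/MeOH 1:1, rt
Reagents that add atoms: none
Why: Catalytic hydrogenolysis cleaves all five benzyl ethers under conditions that leave the aryl methyl ether and the flavone C2=C3 bond intact.

**Compound list**
1 | 1-(2,4,6-trihydroxyphenyl)ethanone (phloroacetophenone) | CC(=O)c1c(O)cc(O)cc1O | starting material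
2 | 1-(2,6-dihydroxy-4-methoxyphenyl)ethanone | CC(=O)c1c(O)cc(OC)cc1O | intermediate
3 | 1-[2-(benzyloxy)-6-hydroxy-4-methoxyphenyl]ethanone | CC(=O)c1c(O)cc(OC)cc1OCc1ccccc1 | intermediate
4 | 1-[6-(benzyloxy)-2-hydroxy-3-iodo-4-methoxyphenyl]ethanone | CC(=O)c1c(O)c(I)c(OC)cc1OCc1ccccc1 | intermediate
5 | 1-[6-(benzyloxy)-3-iodo-4-methoxy-2-(methoxymethoxy)phenyl]ethanone | CC(=O)c1c(OCOC)c(I)c(OC)cc1OCc1ccccc1 | intermediate
6 | 1-[6-(benzyloxy)-4-methoxy-2-(methoxymethoxy)-3-(4,4,5,5-tetramethyl-1,3,2-dioxaborolan-2-yl)phenyl]ethanone (fragment 1) | CC(=O)c1c(OCOC)c(B2OC(C)(C)C(C)(C)O2)c(OC)cc1OCc1ccccc1 | intermediate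
7 | 1-[4-(benzyloxy)-2,6-dihydroxyphenyl]ethanone | CC(=O)c1c(O)cc(OCc2ccccc2)cc1O | intermediate
8 | 1-[4-(benzyloxy)-2-hydroxy-6-(methoxymethoxy)phenyl]ethanone | CC(=O)c1c(O)cc(OCc2ccccc2)cc1OCOC | intermediate
9 | 1-[4-(benzyloxy)-2-hydroxy-3-iodo-6-(methoxymethoxy)phenyl]ethanone | CC(=O)c1c(O)c(I)c(OCc2ccccc2)cc1OCOC | intermediate
10 | 1-[2,4-bis(benzyloxy)-3-iodo-6-(methoxymethoxy)phenyl]ethanone (fragment 2) | CC(=O)c1c(OCc2ccccc2)c(I)c(OCc2ccccc2)cc1OCOC | intermediate
11 | 1,1'-[2',4,6'-tris(benzyloxy)-6-methoxy-2,4'-bis(methoxymethoxy)biphenyl-3,3'-diyl]diethanone (racemic axis) | CC(=O)c1c(OCOC)c(-c2c(OCc3ccccc3)c(C(C)=O)c(OCOC)cc2OCc2ccccc2)c(OC)cc1OCc1ccccc1 | intermediate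
12 | 1,1'-[2',4,6'-tris(benzyloxy)-2,4'-dihydroxy-6-methoxybiphenyl-3,3'-diyl]diethanone | CC(=O)c1c(O)c(-c2c(OCc3ccccc3)c(C(C)=O)c(O)cc2OCc2ccccc2)c(OC)cc1OCc1ccccc1 | intermediate
13 | 4-(benzyloxy)benzaldehyde | O=Cc1ccc(OCc2ccccc2)cc1 | starting material
14 | 1,1'-[2',4,6'-tris(benzyloxy)-2,4'-dihydroxy-6-methoxybiphenyl-3,3'-diyl]bis{3-[4-(benzyloxy)phenyl]-3-hydroxypropan-1-one} (bis-aldol adduct, mixture of diastereomers, not isolated) | O=C(CC(O)c1ccc(OCc2ccccc2)cc1)c1c(O)c(-c2c(OCc3ccccc3)c(C(=O)CC(O)c3ccc(OCc4ccccc4)cc3)c(O)cc2OCc2ccccc2)c(OC)cc1OCc1ccccc1 | intermediate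
15 | (2E,2'E)-1,1'-[2',4,6'-tris(benzyloxy)-2,4'-dihydroxy-6-methoxybiphenyl-3,3'-diyl]bis{3-[4-(benzyloxy)phenyl]prop-2-en-1-one} | O=C(/C=C/c1ccc(OCc2ccccc2)cc1)c1c(O)c(-c2c(OCc3ccccc3)c(C(=O)/C=C/c3ccc(OCc4ccccc4)cc3)c(O)cc2OCc2ccccc2)c(OC)cc1OCc1ccccc1 | intermediate
16 | 5-(benzyloxy)-8-{5,7-bis(benzyloxy)-2-[4-(benzyloxy)phenyl]-4-oxochroman-6-yl}-2-[4-(benzyloxy)phenyl]-7-methoxychroman-4-one (bis-flavanone, mixture of diastereomers, not isolated) | COc1cc(OCc3ccccc3)c2C(=O)CC(c3ccc(OCc4ccccc4)cc3)Oc2c1-c1c(OCc3ccccc3)cc2OC(c3ccc(OCc4ccccc4)cc3)CC(=O)c2c1OCc1ccccc1 | intermediate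
17 | 5-(benzyloxy)-8-{5,7-bis(benzyloxy)-2-[4-(benzyloxy)phenyl]-4-oxo-4H-chromen-6-yl}-2-[4-(benzyloxy)phenyl]-7-methoxy-4H-chromen-4-one | COc1cc(OCc3ccccc3)c2c(=O)cc(-c3ccc(OCc4ccccc4)cc3)oc2c1-c1c(OCc3ccccc3)cc2oc(-c3ccc(OCc4ccccc4)cc3)cc(=O)c2c1OCc1ccccc1 | intermediate
18 | 5-hydroxy-8-[5,7-dihydroxy-2-(4-hydroxyphenyl)-4-oxo-4H-chromen-6-yl]-2-(4-hydroxyphenyl)-7-methoxy-4H-chromen-4-one (7'-O-methylagathisflavone) | COc1cc(O)c2c(=O)cc(-c3ccc(O)cc3)oc2c1-c1c(O)cc2oc(-c3ccc(O)cc3)cc(=O)c2c1O | target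

**Totals**
Total steps: 14. Longest linear sequence: 10 steps (1, 2, 3, 4, 5, 6, 11, 12, 15, 17, 18; steps 1–5 and 10–14). The second branch (steps 6–9) joins at step 10.

**Steps most likely to fail**

Step 10, the tetra-ortho-substituted Suzuki–Miyaura coupling, may suffer protodeboronation of 6 or stall. The fallback is a mixed Ullmann reductive coupling that needs no boron partner. It sets out from iodide 5 (3 equiv) and iodide 10, heated with activated Cu powder in DMF at 140 °C. The cross-coupled biaryl is separated from the two homodimers by chromatography, and the sequence comes back to the route at 11. No new compound is made (none, F0).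

Step 5, the Miyaura borylation of a di-ortho-substituted electron-rich iodide, may give protodeiodination. The fallback changes the nucleophile from boron to zinc. It sets out from 5: Zn dust and LiCl in THF at 50 °C insert into the C–I bond, with the ketone tolerated, to give [3-acetyl-4-(benzyloxy)-6-methoxy-2-(methoxymethoxy)phenyl]zinc iodide F1. This is not isolated and is coupled with 10 in a Negishi reaction (Pd2(dba)3, RuPhos, THF/NMP, 70 °C), coming back to the route at 11.

Step 13, the double oxidative cyclisation, may close the hindered phenol next to the biaryl axis incompletely or lose 5-O-benzyl groups. The fallback is a Baker–Venkataraman route that sets out from 12 and bypasses the chalcone. Both phenols are acylated with 4-(benzyloxy)benzoyl chloride (O=C(Cl)c1ccc(OCc2ccccc2)cc1; pyridine, DMAP, 60 °C) to give 3,3'-diacetyl-2',4,6'-tris(benzyloxy)-6-methoxybiphenyl-2,4'-diyl bis[4-(benzyloxy)benzoate] F2. KOH in pyridine at 50 °C shifts both aroyl groups from O to C to give 1,1'-[2',4,6'-tris(benzyloxy)-2,4'-dihydroxy-6-methoxybiphenyl-3,3'-diyl]bis{3-[4-(benzyloxy)phenyl]propane-1,3-dione} F3. Cyclodehydration with p-TsOH in toluene at 90 °C then comes back to the route at 17.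

**Further compounds**
F1 | step 5 | [3-acetyl-4-(benzyloxy)-6-methoxy-2-(methoxymethoxy)phenyl]zinc iodide | CC(=O)c1c(OCOC)c([Zn]I)c(OC)cc1OCc1ccccc1
F0 | step 10 | none | none
F2 | step 13 | 3,3'-diacetyl-2',4,6'-tris(benzyloxy)-6-methoxybiphenyl-2,4'-diyl bis[4-(benzyloxy)benzoate] | CC(=O)c1c(OC(=O)c2ccc(OCc3ccccc3)cc2)c(-c2c(OCc3ccccc3)c(C(C)=O)c(OC(=O)c3ccc(OCc4ccccc4)cc3)cc2OCc2ccccc2)c(OC)cc1OCc1ccccc1
F3 | step 13 | 1,1'-[2',4,6'-tris(benzyloxy)-2,4'-dihydroxy-6-methoxybiphenyl-3,3'-diyl]bis{3-[4-(benzyloxy)phenyl]propane-1,3-dione} | O=C(CC(=O)c1ccc(OCc2ccccc2)cc1)c1c(O)c(-c2c(OCc3ccccc3)c(C(=O)CC(=O)c3ccc(OCc4ccccc4)cc3)c(O)cc2OCc2ccccc2)c(OC)cc1OCc1ccccc1
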